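**Strategy**

Ring A (C1–C5) together with its exocyclic neighbour C6 is read as a ring-contracted p-menthane: C1 with its methyl, C2, C3, the carbinol C4 with its isopropyl group, C5 and C6 map onto (S)-terpinen-4-ol. Everything rests on the C1–C5 disconnection, made by a photochemical Wolff ring contraction: in a 6-diazo-2-allyl-2-methylcyclohexanone the quaternary C1 shifts from the carbonyl carbon C6 to C5, closing the cyclopentane and pushing C6 out of the ring as an acyl group, with C1 and C4 already set. Ring B is then closed at C8=C9 by ring-closing metathesis, and hydroxyl-directed reduction, hydroxyl-directed epoxidation and acylation finish the target.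

Key step: step 6

Remark: (S)-(+)-terpinen-4-ol of high enantiomeric purity is assumed to be purchasable; atoms are numbered as in daucane (C1 angular carbon carrying the C15 methyl, C4 carbinol, C5 ring-fusion CH, C6 acyloxy carbon, C8 and C9 epoxide carbons; ring A five-membered, ring B seven-membered).

**Route**

Step 1
Reactants: 1 (S)-(+)-terpinen-4-ol
Product: 2 (1S)-4-methyl-1-(propan-2-yl)cyclohexane-1,3-diol (diastereomer mixture at C3 and C4 of the cyclohexane)
Conditions: BH3·THF, THF, 0 to 23 °C; then NaOH, H2O2, H2O, 0 °C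
Reagents that add atoms: hydrogen peroxide OO
Why: Hydroboration–oxidation puts the hydroxyl on the less substituted alkene carbon (the future C6) and leaves the C4 carbinol of the chiral pool untouched, while the two new centres form as a mixture that is erased in steps 2 and 3.

Step 2
Reactants: 2 (1S)-4-methyl-1-(propan-2-yl)cyclohexane-1,3-diol
Product: 3 (5S)-5-hydroxy-2-methyl-5-(propan-2-yl)cyclohexan-1-one (C2 epimers)
Conditions: Dess–Martin periodinane, NaHCO3, CH2Cl2, 0 to 23 °C
Reagents that add atoms: none
Why: Dess–Martin oxidation converts only the secondary alcohol, and its buffered neutral medium should spare the β-hydroxy ketone from dehydration or retro-aldol cleavage, so C4 stays intact and no stereocentre is set.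

Step 3
Reactants: 3 (5S)-5-hydroxy-2-methyl-5-(propan-2-yl)cyclohexan-1-one
Product: 4 trimethyl({(5S)-2-methyl-5-(propan-2-yl)-5-[(trimethylsilyl)oxy]cyclohex-1-en-1-yl}oxy)silane
Conditions: Me3SiCl, NaI, Et3N, MeCN, 23 °C
Reagents that add atoms: chlorotrimethylsilane C[Si](C)(C)Cl
Why: Silylation under thermodynamic control (Me3SiI formed in the flask) caps the tertiary alcohol and should give the more substituted silyl enol ether towards the methyl-bearing carbon (the future C1), which removes the unset methyl centre and fixes the site of allylation.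

Step 4
Reactants: 4 bis-silylated enol ether; 5 diallyl carbonate
Product: 6 (2R,5S)-2-methyl-5-(propan-2-yl)-2-(prop-2-en-1-yl)-5-[(trimethylsilyl)oxy]cyclohexan-1-one
Conditions: Pd2(dba)3 (2.5 mol%), (R)-t-BuPHOX (6 mol%), Bu4N[Ph3SiF2] (35 mol%), THF, 25 °C
Reagents that add atoms: none
Why: Enantioselective Tsuji allylation of the silyl enol ether forms the quaternary C1 at the only enolate carbon available, and its configuration (allyl trans to OSiMe3) should be set by the (R)-ligand, the enantiomer that leads to (R)-2-allyl-2-methylcyclohexanone in the unsubstituted case, reinforced by axial attack anti to the axial silyloxy group.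

Step 5
Reactants: 6 allyl methyl ketone
Product: 8 (2R,5R)-6-diazo-2-methyl-5-(propan-2-yl)-2-(prop-2-en-1-yl)-5-[(trimethylsilyl)oxy]cyclohexan-1-one, via trifluoroacetyl ketone 7 (not isolated)
Conditions: LiN(SiMe3)2, THF, −78 °C; CF3CO2CH2CF3; aq. HCl work-up; then MeSO2N3, Et3N, H2O, MeCN, 23 °C
Reagents that add atoms: methanesulfonyl azide CS(=O)(=O)N=[N+]=[N-]
Why: Deprotonation can occur only at C5 because C1 is quaternary, C-trifluoroacetylation activates that position and deacylative Regitz diazo transfer installs the diazo group there, the −78 °C enolate being too short-lived to expel the β-silyloxy group; no stereocentre is formed.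

Step 6
Reactants: 8 α-diazo ketone
Product: 10 (2R,5R)-N-methoxy-N,2-dimethyl-5-(propan-2-yl)-2-(prop-2-en-1-yl)-5-[(trimethylsilyl)oxy]cyclopentane-1-carboxamide (C1 epimers of the cyclopentane, that is C5 of the target), via ketene 9 (not isolated)
Conditions: hν (medium-pressure Hg lamp, Pyrex), MeNHOMe (3 equiv), THF, 0 °C
Reagents that add atoms: N,O-dimethylhydroxylamine CNOC
Why: Irradiation expels N2 from the cyclic, s-Z-locked α-diazo ketone while the quaternary carbon C1 shifts from the carbonyl carbon C6 to the diazo carbon C5 in a concerted Wolff rearrangement, so the C1–C5 bond forms as C6 leaves the ring and becomes the ketene carbon, which the amine traps as the Weinreb amide. The closest known reaction type is the photochemical Wolff ring contraction of 2-diazocycloalkanones to cycloalkanecarboxylic acid derivatives. Ring A (C1–C5) closes by a 1,2-alkyl shift, a six- to five-membered ring contraction, and no other ring is made in this step. C1 migrates with retention, so its configuration from step 4 is carried over, C4 is untouched, and the new centre C5 arises by protonation of the amide enol without reliable face control and is therefore set only in step 7. The step needs the Wolff shift to outrun carbene 1,2-shifts from C4 and cyclopropanation of the allyl group. Direct, unsensitised excitation of an s-Z diazo ketone, which rearranges in concert with N2 loss, and the fact that C1 is the only group on C6 able to migrate should secure this.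

Step 7
Reactants: 10 Weinreb amide
Product: 12 (1R,2R,5R)-2-methyl-5-(propan-2-yl)-2-(prop-2-en-1-yl)-5-[(trimethylsilyl)oxy]cyclopentane-1-carbaldehyde, via aldehyde epimer mixture 11 (not isolated)
Conditions: LiAlH4, THF, −78 to 0 °C; aq. potassium sodium tartrate work-up; then DBU (0.2 equiv), CH2Cl2, 23 °C
Reagents that add atoms: none
Why: Weinreb amide reduction stops at the aldehyde through the chelated tetrahedral intermediate, and base-mediated enolisation should then equilibrate C5 under thermodynamic control to the epimer whose formyl group is trans to the isopropyl and allyl groups and cis to the smaller OSiMe3 and CH3.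

Step 8
Reactants: 12 aldehyde; 13 2-methylallylmagnesium chloride, CH2=C(CH3)CH2MgCl
Product: 15 (1R,2S,3R)-2-(1-hydroxy-3-methylbut-3-en-1-yl)-3-methyl-1-(propan-2-yl)-3-(prop-2-en-1-yl)cyclopentan-1-ol (epimers at the side-chain carbinol C6), via trimethylsilyl ether adduct 14 (not isolated)
Conditions: THF, −78 to 0 °C; then 1 M HCl, THF, 23 °C
Reagents that add atoms: none
Why: Grignard addition of the allylic reagent to the hindered aldehyde builds the C6–C7 bond and the acidic work-up cleaves the tertiary trimethylsilyl ether; the new C6 centre forms without reliable control and is reset in steps 10 and 11.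

Step 9
Reactants: 15 diene diol
Product: 16 (3R,3aS,8aR)-6,8a-dimethyl-3-(propan-2-yl)-1,2,3,3a,4,5,8,8a-octahydroazulene-3,4-diol (C4 epimers of the azulene, that is C6 of the target)
Conditions: second-generation Grubbs catalyst (5 mol%), CH2Cl2 (0.005 M), 40 °C
Reagents that add atoms: none
Why: Ring-closing metathesis joins the allyl group on C1 and the 1,1-disubstituted methallyl alkene to close ring B as the trans-fused cycloheptene with the trisubstituted C8=C9 bond and sets no stereocentre.

Step 10
Reactants: 16 bicyclic diol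
Product: 17 (3R,3aR,8aR)-3-hydroxy-6,8a-dimethyl-3-(propan-2-yl)-2,3,3a,5,8,8a-hexahydroazulen-4(1H)-one
Conditions: Dess–Martin periodinane, NaHCO3, CH2Cl2, 0 to 23 °C
Reagents that add atoms: none
Why: Dess–Martin oxidation touches only the secondary C6 alcohol, so both C6 epimers converge on one β-hydroxy ketone under neutral conditions that should leave C5 and the β,γ-alkene in place.

Step 11
Reactants: 17 β-hydroxy ketone
Product: 18 jaeschkeanadiol, (3R,3aS,4S,8aR)-6,8a-dimethyl-3-(propan-2-yl)-1,2,3,3a,4,5,8,8a-octahydroazulene-3,4-diol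
Conditions: Me4N[BH(OAc)3], AcOH, MeCN, −20 °C
Reagents that add atoms: none
Why: In this Evans–Saksena reduction the C4 hydroxyl, which lies on the β face cis to C6 on ring A, should bind boron and deliver hydride intramolecularly to the β face of the C6 carbonyl, giving the 1,3-anti diol with the 6α-hydroxyl.

Step 12
Reactants: 18 jaeschkeanadiol
Product: 19 8α,9α-epoxyjaeschkeanadiol, (1R,4R,5S,6S,8R,9S)-8,9-epoxydaucane-4,6-diol
Conditions: VO(acac)2 (5 mol%), t-BuOOH, CH2Cl2, 0 to 23 °C
Reagents that add atoms: tert-butyl hydroperoxide CC(C)(C)OO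
Why: In this vanadium-catalysed hydroxyl-directed epoxidation the homoallylic secondary 6α-hydroxyl should bind the metal peroxide and deliver oxygen to the α face of C8=C9, the face also left open by the β-oriented C15 methyl, while the tertiary 4β-hydroxyl is too remote to compete.

Step 13
Reactants: 19 epoxy diol; 20 3,4-dimethoxybenzoyl chloride
Product: 21 (1R,4R,5S,6S,8R,9S)-8,9-epoxy-4-hydroxydaucan-6-yl 3,4-dimethoxybenzoate (CNP0251065.1)
Conditions: Et3N, DMAP (0.2 equiv), CH2Cl2, 0 to 23 °C
Reagents that add atoms: none
Why: DMAP-catalysed acylation should occur only at the secondary C6 hydroxyl because the tertiary C4 hydroxyl next to the isopropyl group is inert under these conditions, and the basic medium keeps the trisubstituted epoxide intact.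

**Compound list**

1 | (S)-(+)-terpinen-4-ol, (1S)-4-methyl-1-(propan-2-yl)cyclohex-3-en-1-ol | CC1=CC[C@](O)(C(C)C)CC1 | starting material
2 | (1S)-4-methyl-1-(propan-2-yl)cyclohexane-1,3-diol (mixture at C3 and C4) | CC1CC[C@@](O)(C(C)C)CC1O | intermediate
3 | (5S)-5-hydroxy-2-methyl-5-(propan-2-yl)cyclohexan-1-one (C2 epimers) | CC1CC[C@@](O)(C(C)C)CC1=O | intermediate
4 | trimethyl({(5S)-2-methyl-5-(propan-2-yl)-5-[(trimethylsilyl)oxy]cyclohex-1-en-1-yl}oxy)silane | CC1=C(O[Si](C)(C)C)C[C@](O[Si](C)(C)C)(C(C)C)CC1 | intermediate
5 | diallyl carbonate | C=CCOC(=O)OCC=C | starting material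
6 | (2R,5S)-2-methyl-5-(propan-2-yl)-2-(prop-2-en-1-yl)-5-[(trimethylsilyl)oxy]cyclohexan-1-one | C=CC[C@@]1(C)CC[C@@](O[Si](C)(C)C)(C(C)C)CC1=O | intermediate
7 | 6-(trifluoroacetyl) derivative of 6 (1,3-diketone, epimers at the acylated carbon) | C=CC[C@@]1(C)CC[C@@](O[Si](C)(C)C)(C(C)C)C(C(=O)C(F)(F)F)C1=O | intermediate (not isolated)
8 | (2R,5R)-6-diazo-2-methyl-5-(propan-2-yl)-2-(prop-2-en-1-yl)-5-[(trimethylsilyl)oxy]cyclohexan-1-one | C=CC[C@@]1(C)CC[C@@](O[Si](C)(C)C)(C(C)C)C(=[N+]=[N-])C1=O | intermediate
9 | [(2R,5R)-2-methyl-5-(propan-2-yl)-2-(prop-2-en-1-yl)-5-[(trimethylsilyl)oxy]cyclopentylidene]methanone (ketene) | C=CC[C@@]1(C)CC[C@@](O[Si](C)(C)C)(C(C)C)C1=C=O | intermediate (not isolated)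
10 | (2R,5R)-N-methoxy-N,2-dimethyl-5-(propan-2-yl)-2-(prop-2-en-1-yl)-5-[(trimethylsilyl)oxy]cyclopentane-1-carboxamide (C1 epimers) | C=CC[C@@]1(C)CC[C@@](O[Si](C)(C)C)(C(C)C)C1C(=O)N(C)OC | intermediate
11 | (2R,5R)-2-methyl-5-(propan-2-yl)-2-(prop-2-en-1-yl)-5-[(trimethylsilyl)oxy]cyclopentane-1-carbaldehyde (C1 epimers) | C=CC[C@@]1(C)CC[C@@](O[Si](C)(C)C)(C(C)C)C1C=O | intermediate (not isolated)
12 | (1R,2R,5R)-2-methyl-5-(propan-2-yl)-2-(prop-2-en-1-yl)-5-[(trimethylsilyl)oxy]cyclopentane-1-carbaldehyde | C=CC[C@@]1(C)CC[C@@](O[Si](C)(C)C)(C(C)C)[C@@H]1C=O | intermediate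
13 | 2-methylallylmagnesium chloride | CC(=C)C[Mg]Cl | starting material
14 | trimethylsilyl ether of 15 (adduct before acidic work-up, C6 epimers) | C=CC[C@@]1(C)CC[C@@](O[Si](C)(C)C)(C(C)C)[C@@H]1C(O)CC(C)=C | intermediate (not isolated)
15 | (1R,2S,3R)-2-(1-hydroxy-3-methylbut-3-en-1-yl)-3-methyl-1-(propan-2-yl)-3-(prop-2-en-1-yl)cyclopentan-1-ol (C6 epimers) | C=CC[C@@]1(C)CC[C@@](O)(C(C)C)[C@@H]1C(O)CC(C)=C | intermediate
16 | (3R,3aS,8aR)-6,8a-dimethyl-3-(propan-2-yl)-1,2,3,3a,4,5,8,8a-octahydroazulene-3,4-diol (C4 epimers) | OC1CC(C)=CC[C@@]2(C)CC[C@@](O)(C(C)C)[C@H]12 | intermediate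
17 | (3R,3aR,8aR)-3-hydroxy-6,8a-dimethyl-3-(propan-2-yl)-2,3,3a,5,8,8a-hexahydroazulen-4(1H)-one | O=C1CC(C)=CC[C@@]2(C)CC[C@@](O)(C(C)C)[C@H]12 | intermediate
18 | jaeschkeanadiol, (3R,3aS,4S,8aR)-6,8a-dimethyl-3-(propan-2-yl)-1,2,3,3a,4,5,8,8a-octahydroazulene-3,4-diol | O[C@H]1CC(C)=CC[C@@]2(C)CC[C@@](O)(C(C)C)[C@H]12 | intermediate
19 | 8α,9α-epoxyjaeschkeanadiol, (1R,4R,5S,6S,8R,9S)-8,9-epoxydaucane-4,6-diol | O[C@H]1C[C@@]2(C)O[C@H]2C[C@@]2(C)CC[C@@](O)(C(C)C)[C@H]12 | intermediate
20 | 3,4-dimethoxybenzoyl chloride | COc1ccc(C(Cl)=O)cc1OC | starting material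
21 | (1R,4R,5S,6S,8R,9S)-8,9-epoxy-4-hydroxydaucan-6-yl 3,4-dimethoxybenzoate | COc1ccc(C(=O)O[C@H]2C[C@@]3(C)O[C@H]3C[C@@]3(C)CC[C@@](O)(C(C)C)[C@H]23)cc1OC | target

**Step count and risks**

Total step count: 13. Longest linear sequence: 13 steps (from 1).

Steps most likely to fail:

Step 7. The base-mediated equilibration at C5 may settle at an unfavourable epimer ratio, or the enolate may expel the β-silyloxy group. The fallback sets C5 by inversion in a stereospecific pinacol-type ring contraction instead of by equilibration; it sets out from ketone 6, comes back at aldehyde 12, replaces steps 5 to 7 and still forms the C1–C5 bond by a 1,2-shift of C1. The potassium enolate of 6 (KN(SiMe3)2, THF, −78 °C) would be hydroxylated with 2-(phenylsulfonyl)-3-phenyloxaziridine and the product equilibrated with Et3N to the equatorial epimer, the α-hydroxy ketone F1 (hydroxyl cis to OSiMe3). MsCl and Et3N would give the mesylate F2, and NaBH4 in MeOH the hydroxy mesylate F3. Et3Al in CH2Cl2 should then trigger migration of C1 from the carbinol carbon C6 to C5, anti to the equatorial mesylate, giving 12 with the formyl group in place and C5 fixed by inversion.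

Step 4. Facial selectivity at the new quaternary C1 may be poor, or fluoride may strip the tertiary silyl ether and open the ring by retro-aldol cleavage. The fallback changes from the intermolecular fluoride-triggered allylation to an intramolecular decarboxylative allylation of a preformed, regiodefined enol carbonate; it sets out from 4 and comes back at 6. MeLi (THF, 0 °C) should cleave only the enol silyl ether, and trapping of the lithium enolate with allyl chloroformate would give the allyl enol carbonate F4. Pd2(dba)3 with (R)-t-BuPHOX in THF would then ionise it to the enolate and allyl fragments and recombine them at C1 with loss of CO2, without fluoride.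

Step 12. Oxygen delivery may show insufficient face selectivity, or the Lewis-acidic medium may induce transannular opening of the new epoxide by the C4 hydroxyl. The fallback delivers the oxygen through a temporary carbonate tether; it sets out from 18 and comes back at 19. Di-tert-butyl dicarbonate and DMAP would give the C6 tert-butyl carbonate F5. IBr (toluene/CH2Cl2, −80 °C) should then close the six-membered iodo carbonate F6, the carbonate oxygen adding to C8 on the α face and iodine to C9 on the β face. K2CO3 in MeOH would cleave the carbonate, and the C8 alkoxide would displace the anti iodide at C9 to give the α-epoxide 19 with the C6 hydroxyl free.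

**Further compounds**

F1 | step 7 | (2R,5R,6S)-6-hydroxy-2-methyl-5-(propan-2-yl)-2-(prop-2-en-1-yl)-5-[(trimethylsilyl)oxy]cyclohexan-1-one | C=CC[C@@]1(C)CC[C@@](O[Si](C)(C)C)(C(C)C)[C@H](O)C1=O
F2 | step 7 | methanesulfonate of F1 | C=CC[C@@]1(C)CC[C@@](O[Si](C)(C)C)(C(C)C)[C@H](OS(C)(=O)=O)C1=O
F3 | step 7 | hydroxy mesylate from reduction of F2 (carbinol epimers) | C=CC[C@@]1(C)CC[C@@](O[Si](C)(C)C)(C(C)C)[C@H](OS(C)(=O)=O)C1O
F4 | step 4 | allyl (5S)-2-methyl-5-(propan-2-yl)-5-[(trimethylsilyl)oxy]cyclohex-1-en-1-yl carbonate | CC1=C(OC(=O)OCC=C)C[C@](O[Si](C)(C)C)(C(C)C)CC1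
F5 | step 12 | C6 tert-butyl carbonate of jaeschkeanadiol | CC(C)(C)OC(=O)O[C@H]1CC(C)=CC[C@@]2(C)CC[C@@](O)(C(C)C)[C@H]12
F6 | step 12 | 9β-iodo 6α,8α-cyclic carbonate of the 4,6,8-triol | O=C1O[C@H]2C[C@@](C)(O1)[C@H](I)C[C@@]3(C)CC[C@@](O)(C(C)C)[C@H]23
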